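**Plan**

1. Ring B is disconnected first, at C1'–C2', C2'–C3' and C5'–C6', into a C2-ethynyl chromanone, an alkenyl(methoxy)carbene complex of chromium and one CO. This works because ring B is a benzene with para oxygens at C2' and C5' whose C1' (bonded to C2 of ring C) lies ortho to the C2' hydroxyl, which is the pattern a Dötz benzannulation produces.
2. Further cuts: C3–O (Rubottom oxidation), C2–alkyne (alkynylation of a chromone), ring C (enaminone closure on a 2-hydroxyacetophenone), C8–allyl (Claisen), and ring A back to 2-methoxyresorcinol.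
3. Forward: ring A is functionalised first, ring C is closed second, and ring B is built last on the C2 ethynyl group. The prenyl group is made from allyl by cross-metathesis after the peracid step, so no peracid meets it.
4. Stereochemistry: C2 comes from the chiral copper catalyst in the alkynylation; C3 comes from epoxidation anti to the C2 substituent (2,3-trans). Neither centre is touched afterwards.

Key step: step 13

Remark: the parent vinyl(methoxy)carbene complex polymerises readily, so its trans-2-trimethylsilyl derivative 27 is used as a stable equivalent; silicon is expected to leave C3' during aromatisation.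
Assumption: the StackPhos antipode used is the one that gives the (2S) enol ether 17; the sense of induction is to be confirmed on the first batch and the other antipode used if needed.

**Route**

Step 1
Reactants: 1 2-methoxyresorcinol
Product: 2 2-methoxy-1,3-bis(methoxymethoxy)benzene
Conditions: MOMCl (2.4 equiv), iPr2NEt, CH2Cl2, 0 → 23 °C
Reagents that add atoms: chloromethyl methyl ether (MOMCl), COCCl
Why: Williamson-type O-alkylation of both phenols installs acetal ethers that tolerate organolithiums, 190 °C, peracid and the ruthenium and chromium carbenes used later, and that are removed together by acid in the last step.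

Step 2
Reactants: 2 2-methoxy-1,3-bis(methoxymethoxy)benzene
Product: 4 4-methoxy-3,5-bis(methoxymethoxy)phenol, via aryl pinacolboronate 3 (not isolated)
Conditions: [Ir(OMe)(cod)]2 (1.5 mol%), 4,4'-di-tert-butyl-2,2'-bipyridine (3 mol%), B2pin2, THF, 80 °C; then NaOH, H2O2, H2O, 0 °C
Reagents that add atoms: hydrogen peroxide, OO
Why: Sterically governed iridium-catalysed C–H borylation attacks the only C–H without an ortho neighbour (C5 of the 1,2,3-trioxygenated ring), and basic peroxide oxidation of the C–B bond gives the phenol whose oxygen becomes O1.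

Step 3
Reactants: 4 4-methoxy-3,5-bis(methoxymethoxy)phenol
Product: 5 2-bromo-4-methoxy-3,5-bis(methoxymethoxy)phenol
Conditions: NBS (1.0 equiv), CH2Cl2, −78 → −40 °C
Reagents that add atoms: N-bromosuccinimide, O=C1CCC(=O)N1Br
Why: Electrophilic aromatic bromination: para to the hydroxyl is blocked, the two ortho positions are equivalent, and the first bromine deactivates the ring enough for one equivalent of NBS at low temperature to stop at the monobromide.

Step 4
Reactants: 5 2-bromo-4-methoxy-3,5-bis(methoxymethoxy)phenol; 6 N-methoxy-N-methylacetamide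
Product: 8 1-[2-hydroxy-5-methoxy-4,6-bis(methoxymethoxy)phenyl]ethan-1-one, via dilithio phenoxide 7 (not isolated)
Conditions: n-BuLi (2.2 equiv), THF, −78 °C; 6, −78 → 0 °C; AcOH
Reagents that add atoms: 6 N-methoxy-N-methylacetamide, CON(C)C(C)=O
Why: Deprotonation of the phenol and bromine–lithium exchange give the dilithio species 7, whose aryllithium adds once to the amide (Weinreb ketone synthesis) because the chelated tetrahedral adduct persists until the acetic acid quench.

Step 5
Reactants: 8 1-[2-hydroxy-5-methoxy-4,6-bis(methoxymethoxy)phenyl]ethan-1-one; 9 allyl bromide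
Product: 10 1-[2-(allyloxy)-5-methoxy-4,6-bis(methoxymethoxy)phenyl]ethan-1-one
Conditions: K2CO3, DMF, 60 °C
Reagents that add atoms: 9 allyl bromide, C=CCBr
Why: Williamson ether synthesis on the only free phenol, carbonate in DMF being enough to overcome its hydrogen bond to the ketone.

Step 6
Reactants: 10 1-[2-(allyloxy)-5-methoxy-4,6-bis(methoxymethoxy)phenyl]ethan-1-one
Product: 11 1-[3-allyl-2-hydroxy-5-methoxy-4,6-bis(methoxymethoxy)phenyl]ethan-1-one
Conditions: N,N-diethylaniline, 190 °C
Reagents that add atoms: none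
Why: Aromatic Claisen rearrangement: the [3,3] shift can deliver the allyl group only to the single unsubstituted ortho carbon (the future C8), tautomerisation returns the hydrogen-bonded phenol, and aryl MOM ethers tolerate heat in this neutral amine medium.

Step 7
Reactants: 11 1-[3-allyl-2-hydroxy-5-methoxy-4,6-bis(methoxymethoxy)phenyl]ethan-1-one; 12 N,N-dimethylformamide dimethyl acetal
Product: 14 8-allyl-6-methoxy-5,7-bis(methoxymethoxy)-4H-chromen-4-one, via enaminone 13 (not isolated)
Conditions: 12, toluene, 95 °C; then AcOH, toluene, 60 °C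
Reagents that add atoms: 12 N,N-dimethylformamide dimethyl acetal, COC(OC)N(C)C
Why: Condensation of the methyl ketone with the amide acetal gives the enaminone, and acid-promoted 6-endo addition of the phenol with loss of dimethylamine closes ring C (enaminone route to chromones) under conditions too mild to cleave aryl MOM ethers.

Step 8
Reactants: 14 8-allyl-6-methoxy-5,7-bis(methoxymethoxy)-4H-chromen-4-one; 15 trimethylsilylacetylene
Product: 17 (2S)-8-allyl-4-(tert-butyldimethylsilyloxy)-6-methoxy-5,7-bis(methoxymethoxy)-2-[(trimethylsilyl)ethynyl]-2H-chromene, via benzopyrylium triflate 16 (not isolated)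
Conditions: TBSOTf (1.1 equiv), toluene, 23 °C; then CuI (10 mol%), StackPhos (12 mol%), 15, iPr2NEt, −78 → −40 °C
Reagents that add atoms: tert-butyldimethylsilyl trifluoromethanesulfonate, CC(C)(C)[Si](C)(C)OS(=O)(=O)C(F)(F)F; 15 trimethylsilylacetylene, C#C[Si](C)(C)C
Why: O-silylation of the chromone gives a 4-siloxybenzopyrylium ion to which the acetylide formed from 15, CuI and the chiral P,N ligand adds at C2 (copper-catalysed enantioselective alkynylation of chromone-derived oxocarbenium ions), the ligand selecting the face and so setting C2, while the silyl triflate is consumed by the far more basic pyrone carbonyl before it can attack the MOM acetals.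

Step 9
Reactants: 17 (2S)-8-allyl-4-(tert-butyldimethylsilyloxy)-6-methoxy-5,7-bis(methoxymethoxy)-2-[(trimethylsilyl)ethynyl]-2H-chromene
Product: 19 (2R,3R)-8-allyl-3-(tert-butyldimethylsilyloxy)-6-methoxy-5,7-bis(methoxymethoxy)-2-[(trimethylsilyl)ethynyl]chroman-4-one, via siloxy epoxide 18 (not isolated)
Conditions: mCPBA (1.05 equiv), CH2Cl2, −20 → 23 °C
Reagents that add atoms: 3-chloroperbenzoic acid, OOC(=O)c1cccc(Cl)c1
Why: Rubottom oxidation: the peracid epoxidises the electron-rich enol ether (much faster than the monosubstituted allyl alkene) on the face away from the C2 alkynyl group, and opening to the oxocarbenium ion stabilised by ring A followed by a 1,4-silyl shift gives the trans α-siloxy ketone, which sets C3.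

Step 10
Reactants: 19 (2R,3R)-8-allyl-3-(tert-butyldimethylsilyloxy)-6-methoxy-5,7-bis(methoxymethoxy)-2-[(trimethylsilyl)ethynyl]chroman-4-one; 20 2-methyl-2-butene
Product: 21 (2R,3R)-3-(tert-butyldimethylsilyloxy)-6-methoxy-5,7-bis(methoxymethoxy)-8-(3-methylbut-2-en-1-yl)-2-[(trimethylsilyl)ethynyl]chroman-4-one
Conditions: second-generation Grubbs catalyst (5 mol%), 20/CH2Cl2 (1:1), 40 °C
Reagents that add atoms: 20 2-methyl-2-butene, CC=C(C)C
Why: Olefin cross-metathesis with excess 2-methyl-2-butene converts the allyl arene into the prenyl arene, and the alkyne, capped by silicon, should not enter enyne metathesis.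

Step 11
Reactants: 21 (2R,3R)-3-(tert-butyldimethylsilyloxy)-6-methoxy-5,7-bis(methoxymethoxy)-8-(3-methylbut-2-en-1-yl)-2-[(trimethylsilyl)ethynyl]chroman-4-one
Product: 22 (2R,3R)-3-(tert-butyldimethylsilyloxy)-2-ethynyl-6-methoxy-5,7-bis(methoxymethoxy)-8-(3-methylbut-2-en-1-yl)chroman-4-one
Conditions: AgNO3 (10 mol%), MeOH/H2O/CH2Cl2, 23 °C
Reagents that add atoms: none
Why: Silver-catalysed protodesilylation of the alkynylsilane is neutral, so the secondary TBS ether, the base-sensitive α-siloxy chromanone and both stereocentres should be left untouched.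

Step 12
Reactants: 23 (E)-(2-bromovinyl)trimethylsilane; 24 chromium hexacarbonyl
Product: 27 pentacarbonyl[(2E)-1-methoxy-3-(trimethylsilyl)prop-2-en-1-ylidene]chromium, via alkenyllithium 25 (not isolated), via lithium acylchromate 26 (not isolated)
Conditions: t-BuLi (2.0 equiv), Et2O, −78 °C; Cr(CO)6, −78 → 23 °C; then Me3OBF4, CH2Cl2/H2O, 0 °C
Reagents that add atoms: 24 chromium hexacarbonyl, O=C=[Cr](=C=O)(=C=O)(=C=O)(=C=O)=C=O; trimethyloxonium tetrafluoroborate, C[O+](C)C.F[B-](F)(F)F
Why: Fischer carbene synthesis: the alkenyllithium (from halogen–lithium exchange with retention of the E geometry) adds to a CO ligand and O-methylation of the acyl chromate gives the alkoxycarbene complex, which the β-silyl group protects from the polymerisation that plagues the parent vinyl complex.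

Step 13
Reactants: 22 (2R,3R)-3-(tert-butyldimethylsilyloxy)-2-ethynyl-6-methoxy-5,7-bis(methoxymethoxy)-8-(3-methylbut-2-en-1-yl)chroman-4-one; 27 pentacarbonyl[(2E)-1-methoxy-3-(trimethylsilyl)prop-2-en-1-ylidene]chromium
Product: 29 (2R,3R)-3-(tert-butyldimethylsilyloxy)-2-(2-hydroxy-5-methoxyphenyl)-6-methoxy-5,7-bis(methoxymethoxy)-8-(3-methylbut-2-en-1-yl)chroman-4-one, via aryl trimethylsilyl ether 28 (not isolated)
Conditions: 27 (1.5 equiv), THF (0.05 M), 50 °C, Ar; then air, 23 °C; citric acid, MeOH/H2O, 23 °C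
Reagents that add atoms: 27 pentacarbonyl[(2E)-1-methoxy-3-(trimethylsilyl)prop-2-en-1-ylidene]chromium, COC(/C=C/[Si](C)(C)C)=[Cr](=C=O)(=C=O)(=C=O)(=C=O)=C=O
Why: Dötz benzannulation: after thermal loss of one CO from 27 the terminal alkyne of 22 inserts into the Cr=C bond (C5'–C6'), CO inserts to give a chromium-bound dienylketene (C1'–C2') and a 6π-electrocyclisation (C2'–C3') closes ring B as a cyclohexadienone, so the single new ring arises by pericyclic closure of a ketene assembled by two migratory insertions on the metal. The closest known reaction is the benzannulation of trans-2-silylvinyl(alkoxy)carbene chromium complexes with terminal alkynes, in which the dienone aromatises by a 1,3 shift of silicon from carbon to oxygen; here that gives aryl silyl ether 28, which air frees from chromium and mild acid hydrolyses to phenol 29. No stereocentre is formed, and C2 and C3 are spectators on a propargylic ether that meets only neutral conditions at 50 °C, so their configuration should be carried through. The selectivity needed is regiochemical: the unsubstituted alkyne carbon must bond to the carbene carbon, which the steric bias of a terminal alkyne secures, so that C2 ends ortho to the CO-derived C2' hydroxyl and the para-related oxygens fall at C2' and C5'. The trisubstituted prenyl alkene, the ketone and the acetal and silyl ethers are not expected to engage the carbene.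

Step 14
Reactants: 29 (2R,3R)-3-(tert-butyldimethylsilyloxy)-2-(2-hydroxy-5-methoxyphenyl)-6-methoxy-5,7-bis(methoxymethoxy)-8-(3-methylbut-2-en-1-yl)chroman-4-one
Product: 31 (2R,3R)-3-(tert-butyldimethylsilyloxy)-2-(2,5-dihydroxyphenyl)-6-methoxy-5,7-bis(methoxymethoxy)-8-(3-methylbut-2-en-1-yl)chroman-4-one, via quinone 30 (not isolated)
Conditions: PhI(OAc)2 (1.1 equiv), MeCN/H2O, 0 °C; then Na2S2O4, H2O/EtOAc, 23 °C
Reagents that add atoms: water, O
Why: Oxidative demethylation of a 4-methoxyphenol by a trivalent iodine reagent (water adds para to the activated phenol and methanol leaves) gives the quinone, which dithionite reduces at once to the hydroquinone, while ring A and its 6-methoxy group are inert because they carry no free phenol.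

Step 15
Reactants: 31 (2R,3R)-3-(tert-butyldimethylsilyloxy)-2-(2,5-dihydroxyphenyl)-6-methoxy-5,7-bis(methoxymethoxy)-8-(3-methylbut-2-en-1-yl)chroman-4-one
Product: 32 (2R,3R)-2-(2,5-dihydroxyphenyl)-3,5,7-trihydroxy-6-methoxy-8-(3-methylbut-2-en-1-yl)chroman-4-one
Conditions: HCl (3 M aq)/MeOH, 40 °C, Ar
Reagents that add atoms: none
Why: Acid-catalysed acetal exchange removes both MOM ethers and acidic solvolysis removes the secondary TBS ether in one operation (a deprotection precedented for prenylated flavonoids), and the 2,3-trans arrangement is the thermodynamically preferred one, so it should not be eroded.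

**Compound list**

1 | 2-methoxyresorcinol (2-methoxybenzene-1,3-diol) | COc1c(O)cccc1O | starting material
2 | 2-methoxy-1,3-bis(methoxymethoxy)benzene | COCOc1cccc(OCOC)c1OC | intermediate
3 | 2-[4-methoxy-3,5-bis(methoxymethoxy)phenyl]-4,4,5,5-tetramethyl-1,3,2-dioxaborolane | COCOc1cc(B2OC(C)(C)C(C)(C)O2)cc(OCOC)c1OC | intermediate
4 | 4-methoxy-3,5-bis(methoxymethoxy)phenol | COCOc1cc(O)cc(OCOC)c1OC | intermediate
5 | 2-bromo-4-methoxy-3,5-bis(methoxymethoxy)phenol | COCOc1cc(O)c(Br)c(OCOC)c1OC | intermediate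
6 | N-methoxy-N-methylacetamide | CON(C)C(C)=O | starting material
7 | lithium 2-lithio-4-methoxy-3,5-bis(methoxymethoxy)phenoxide | [Li]Oc1cc(OCOC)c(OC)c(OCOC)c1[Li] | intermediate
8 | 1-[2-hydroxy-5-methoxy-4,6-bis(methoxymethoxy)phenyl]ethan-1-one | CC(=O)c1c(O)cc(OCOC)c(OC)c1OCOC | intermediate
9 | allyl bromide | C=CCBr | starting material
10 | 1-[2-(allyloxy)-5-methoxy-4,6-bis(methoxymethoxy)phenyl]ethan-1-one | CC(=O)c1c(OCC=C)cc(OCOC)c(OC)c1OCOC | intermediate
11 | 1-[3-allyl-2-hydroxy-5-methoxy-4,6-bis(methoxymethoxy)phenyl]ethan-1-one | CC(=O)c1c(O)c(CC=C)c(OCOC)c(OC)c1OCOC | intermediate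
12 | N,N-dimethylformamide dimethyl acetal | COC(OC)N(C)C | starting material
13 | (E)-1-[3-allyl-2-hydroxy-5-methoxy-4,6-bis(methoxymethoxy)phenyl]-3-(dimethylamino)prop-2-en-1-one | CN(C)/C=C/C(=O)c1c(O)c(CC=C)c(OCOC)c(OC)c1OCOC | intermediate
14 | 8-allyl-6-methoxy-5,7-bis(methoxymethoxy)-4H-chromen-4-one | COc1c(OCOC)c(CC=C)c2c(c1OCOC)C(=O)C=CO2 | intermediate
15 | trimethylsilylacetylene | C#C[Si](C)(C)C | starting material
16 | 8-allyl-4-(tert-butyldimethylsilyloxy)-6-methoxy-5,7-bis(methoxymethoxy)chromenylium trifluoromethanesulfonate | COc1c(OCOC)c(CC=C)c2[o+]ccc(O[Si](C)(C)C(C)(C)C)c2c1OCOC.[O-]S(=O)(=O)C(F)(F)F | intermediate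
17 | (2S)-8-allyl-4-(tert-butyldimethylsilyloxy)-6-methoxy-5,7-bis(methoxymethoxy)-2-[(trimethylsilyl)ethynyl]-2H-chromene | COc1c(OCOC)c(CC=C)c2c(c1OCOC)C(O[Si](C)(C)C(C)(C)C)=C[C@@H](C#C[Si](C)(C)C)O2 | intermediate
18 | 3,4-epoxide of 17, oxirane oxygen anti to the C2 alkynyl group, silyloxy group still on C4 | COc1c(OCOC)c(CC=C)c2c(c1OCOC)[C@]3(O[Si](C)(C)C(C)(C)C)O[C@@H]3[C@@H](C#C[Si](C)(C)C)O2 | intermediate
19 | (2R,3R)-8-allyl-3-(tert-butyldimethylsilyloxy)-6-methoxy-5,7-bis(methoxymethoxy)-2-[(trimethylsilyl)ethynyl]chroman-4-one | COc1c(OCOC)c(CC=C)c2c(c1OCOC)C(=O)[C@H](O[Si](C)(C)C(C)(C)C)[C@@H](C#C[Si](C)(C)C)O2 | intermediate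
20 | 2-methyl-2-butene | CC=C(C)C | starting material
21 | (2R,3R)-3-(tert-butyldimethylsilyloxy)-6-methoxy-5,7-bis(methoxymethoxy)-8-(3-methylbut-2-en-1-yl)-2-[(trimethylsilyl)ethynyl]chroman-4-one | COc1c(OCOC)c(CC=C(C)C)c2c(c1OCOC)C(=O)[C@H](O[Si](C)(C)C(C)(C)C)[C@@H](C#C[Si](C)(C)C)O2 | intermediate
22 | (2R,3R)-3-(tert-butyldimethylsilyloxy)-2-ethynyl-6-methoxy-5,7-bis(methoxymethoxy)-8-(3-methylbut-2-en-1-yl)chroman-4-one | COc1c(OCOC)c(CC=C(C)C)c2c(c1OCOC)C(=O)[C@H](O[Si](C)(C)C(C)(C)C)[C@@H](C#C)O2 | intermediate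
23 | (E)-(2-bromovinyl)trimethylsilane | Br/C=C/[Si](C)(C)C | starting material
24 | chromium hexacarbonyl | O=C=[Cr](=C=O)(=C=O)(=C=O)(=C=O)=C=O | starting material
25 | (E)-[2-(trimethylsilyl)vinyl]lithium | [Li]/C=C/[Si](C)(C)C | intermediate
26 | lithium pentacarbonyl[(E)-3-(trimethylsilyl)acryloyl]chromate | [Li+].[O-]C(/C=C/[Si](C)(C)C)=[Cr](=C=O)(=C=O)(=C=O)(=C=O)=C=O | intermediate
27 | pentacarbonyl[(2E)-1-methoxy-3-(trimethylsilyl)prop-2-en-1-ylidene]chromium | COC(/C=C/[Si](C)(C)C)=[Cr](=C=O)(=C=O)(=C=O)(=C=O)=C=O | intermediate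
28 | (2R,3R)-3-(tert-butyldimethylsilyloxy)-6-methoxy-5,7-bis(methoxymethoxy)-8-(3-methylbut-2-en-1-yl)-2-[5-methoxy-2-(trimethylsilyloxy)phenyl]chroman-4-one | COc1c(OCOC)c(CC=C(C)C)c2c(c1OCOC)C(=O)[C@H](O[Si](C)(C)C(C)(C)C)[C@@H](c1cc(OC)ccc1O[Si](C)(C)C)O2 | intermediate
29 | (2R,3R)-3-(tert-butyldimethylsilyloxy)-2-(2-hydroxy-5-methoxyphenyl)-6-methoxy-5,7-bis(methoxymethoxy)-8-(3-methylbut-2-en-1-yl)chroman-4-one | COc1c(OCOC)c(CC=C(C)C)c2c(c1OCOC)C(=O)[C@H](O[Si](C)(C)C(C)(C)C)[C@@H](c1cc(OC)ccc1O)O2 | intermediate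
30 | 2-[(2R,3R)-3-(tert-butyldimethylsilyloxy)-6-methoxy-5,7-bis(methoxymethoxy)-8-(3-methylbut-2-en-1-yl)-4-oxochroman-2-yl]cyclohexa-2,5-diene-1,4-dione | COc1c(OCOC)c(CC=C(C)C)c2c(c1OCOC)C(=O)[C@H](O[Si](C)(C)C(C)(C)C)[C@@H](C1=CC(=O)C=CC1=O)O2 | intermediate
31 | (2R,3R)-3-(tert-butyldimethylsilyloxy)-2-(2,5-dihydroxyphenyl)-6-methoxy-5,7-bis(methoxymethoxy)-8-(3-methylbut-2-en-1-yl)chroman-4-one | COc1c(OCOC)c(CC=C(C)C)c2c(c1OCOC)C(=O)[C@H](O[Si](C)(C)C(C)(C)C)[C@@H](c1cc(O)ccc1O)O2 | intermediate
32 | (2R,3R)-2-(2,5-dihydroxyphenyl)-3,5,7-trihydroxy-6-methoxy-8-(3-methylbut-2-en-1-yl)chroman-4-one | COc1c(O)c(CC=C(C)C)c2c(c1O)C(=O)[C@H](O)[C@@H](c1cc(O)ccc1O)O2 | target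

**Step count**

Total: 15 steps. Longest linear sequence: 14 steps (steps 1–11 and 13–15 from 2-methoxyresorcinol); step 12 is a one-step branch.

**Steps most likely to fail**

Step 13 (benzannulation). The process at risk is decomposition of carbene complex 27 faster than its insertion into the hindered, oxygen-flanked alkyne of 22, or diversion of the dienylketene into cyclobutenone, furan or two-alkyne products, so that ring B does not close. The fallback sets out from chromone 14 and returns at target 32, bringing ring B in preformed. [2,5-Bis(methoxymethoxy)phenyl]boronic acid F1, made from hydroquinone bis(methoxymethyl) ether by ortho-lithiation (n-BuLi) and B(OiPr)3, is added to 14 by rhodium-catalysed asymmetric 1,4-addition ([RhCl(C2H4)2]2, chiral diene ligand, KOH, dioxane/H2O) to give the (2S)-flavanone F2. TBSOTf/Et3N converts it into the silyl enol ether F3. Rubottom oxidation with mCPBA, now anti to a large aryl group, gives the trans 3-siloxyflavanone F4. Cross-metathesis with 2-methyl-2-butene gives the prenyl compound F5, and HCl/MeOH removes the four MOM groups and the TBS group to give 32 without the quinone detour.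

Step 8 (alkynylation). The process at risk is low electrophilicity of the donor-rich benzopyrylium ion, loss of the peri MOM group to the silyl triflate, or poor facial discrimination caused by the C5 and C8 substituents. The fallback sets out from acetophenone 11 and returns at 17, forming the O1–C2 bond instead of the C2–alkyne bond. The dianion of 11 (LiN(SiMe3)2, 2.2 equiv, THF, −78 °C) adds to 3-(trimethylsilyl)propynal to give the aldol F6. Dehydration through the mesylate (MsCl, Et3N) gives the (E)-enynone F7. A quinidine- or quinine-derived bifunctional thiourea (the pseudoenantiomer matched to the required C2 configuration) then promotes the asymmetric 6-endo oxa-Michael cyclisation known for 2'-hydroxychalcones, giving the (S)-2-alkynylchromanone F8, and TBSOTf/Et3N converts this into 17. The enantioinduction of the cyclisation would need optimisation.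

Step 9 (Rubottom oxidation). The process at risk is poor facial discrimination by the slim alkynyl group in the epoxidation, or loss of silicon from the opened epoxide giving mixtures of free and silylated ketol. The fallback sets out from 17 and returns at 19, putting facial selection under reagent control. A Shi epoxidation (fructose-derived ketone, KHSO5, K2CO3 buffer, MeCN/dimethoxymethane/H2O, 0 °C) is run with the ketone enantiomer that reinforces attack anti to the alkynyl group. The siloxy epoxide collapses in the aqueous medium to the free trans ketol F9, which TBSCl/imidazole (DMF) converts into 19.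

**Further compounds**

F1 | step 13 | [2,5-bis(methoxymethoxy)phenyl]boronic acid | COCOc1ccc(OCOC)c(B(O)O)c1
F2 | step 13 | (2S)-8-allyl-2-[2,5-bis(methoxymethoxy)phenyl]-6-methoxy-5,7-bis(methoxymethoxy)chroman-4-one | COc1c(OCOC)c(CC=C)c2c(c1OCOC)C(=O)C[C@@H](c1cc(OCOC)ccc1OCOC)O2
F3 | step 13 | (2S)-8-allyl-2-[2,5-bis(methoxymethoxy)phenyl]-4-(tert-butyldimethylsilyloxy)-6-methoxy-5,7-bis(methoxymethoxy)-2H-chromene | COc1c(OCOC)c(CC=C)c2c(c1OCOC)C(O[Si](C)(C)C(C)(C)C)=C[C@@H](c1cc(OCOC)ccc1OCOC)O2
F4 | step 13 | (2R,3R)-8-allyl-2-[2,5-bis(methoxymethoxy)phenyl]-3-(tert-butyldimethylsilyloxy)-6-methoxy-5,7-bis(methoxymethoxy)chroman-4-one | COc1c(OCOC)c(CC=C)c2c(c1OCOC)C(=O)[C@H](O[Si](C)(C)C(C)(C)C)[C@@H](c1cc(OCOC)ccc1OCOC)O2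
F5 | step 13 | (2R,3R)-2-[2,5-bis(methoxymethoxy)phenyl]-3-(tert-butyldimethylsilyloxy)-6-methoxy-5,7-bis(methoxymethoxy)-8-(3-methylbut-2-en-1-yl)chroman-4-one | COc1c(OCOC)c(CC=C(C)C)c2c(c1OCOC)C(=O)[C@H](O[Si](C)(C)C(C)(C)C)[C@@H](c1cc(OCOC)ccc1OCOC)O2
F6 | step 8 | 1-[3-allyl-2-hydroxy-5-methoxy-4,6-bis(methoxymethoxy)phenyl]-3-hydroxy-5-(trimethylsilyl)pent-4-yn-1-one (racemic) | C[Si](C)(C)C#CC(O)CC(=O)c1c(O)c(CC=C)c(OCOC)c(OC)c1OCOC
F7 | step 8 | (E)-1-[3-allyl-2-hydroxy-5-methoxy-4,6-bis(methoxymethoxy)phenyl]-5-(trimethylsilyl)pent-2-en-4-yn-1-one | C[Si](C)(C)C#C/C=C/C(=O)c1c(O)c(CC=C)c(OCOC)c(OC)c1OCOC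
F8 | step 8 | (2S)-8-allyl-6-methoxy-5,7-bis(methoxymethoxy)-2-[(trimethylsilyl)ethynyl]chroman-4-one | COc1c(OCOC)c(CC=C)c2c(c1OCOC)C(=O)C[C@@H](C#C[Si](C)(C)C)O2
F9 | step 9 | (2R,3R)-8-allyl-3-hydroxy-6-methoxy-5,7-bis(methoxymethoxy)-2-[(trimethylsilyl)ethynyl]chroman-4-one | COc1c(OCOC)c(CC=C)c2c(c1OCOC)C(=O)[C@H](O)[C@@H](C#C[Si](C)(C)C)O2
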